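Before any rate constant is fitted, the target can be turned into a plain ratio. The excess is one minus the ratio of left-handed to right-handed substrate, over one plus that ratio, so 80 % needs a ratio no higher than 0.111, which I call the ceiling ratio.

| setting | dusk | spring | summer | flask |
|---|---|---|---|---|
| left-handed substrate | 0.10 M | 0.10 M | 0.050 M | 0.10 M |
| right-handed substrate | 0.10 M | 0.10 M | 0.050 M | 0.10 M |
| coupling partner | 1.5 equiv (fed, over 1.0 h) | 2.4 equiv (fed, over 1.0 h) | 1.1 equiv (fed, over 1.0 h) | 1.10 equiv (fed, over 1.0 h) |
| precatalyst | 20 mol% | 20 mol% | 20 mol% | 20 mol% |
| remark | run made earlier; the fed solution adds 0.20 times the starting volume | run made earlier; the fed solution adds 0.20 times the starting volume | run made earlier; the fed solution adds 0.20 times the starting volume | the fed solution adds 0.20 times the starting volume |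
| time |  |  |  | 4.0 h |

| run | time / h | right-handed substrate / % | left-handed substrate / % | left-handed product / % |
|---|---|---|---|---|
| dusk | 0.667 | 49 | 28 | 20 |
| dusk | 1.33 | 47 | 8 | 43 |
| dusk | 2.00 | 49 | 1 | 49 |
| dusk | 3.00 | 49 | 1 | 51 |
| dusk | 4.00 | 49 | 2 | 50 |
| dusk | 5.00 | 47 | 0 | 51 |
| spring | 0.417 | 50 | 36 | 17 |
| spring | 0.667 | 50 | 16 | 33 |
| spring | 0.833 | 49 | 11 | 39 |
| spring | 1.33 | 48 | 2 | 49 |
| spring | 2.00 | 48 | 0 | 50 |
| spring | 3.00 | 44 | 0 | 49 |
| spring | 5.00 | 44 | 0 | 52 |
| summer | 1.00 | 50 | 35 | 17 |
| summer | 2.00 | 51 | 18 | 31 |
| summer | 3.00 | 48 | 14 | 34 |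
| summer | 4.00 | 51 | 9 | 38 |
| summer | 5.00 | 49 | 9 | 44 |

(standard deviation of a reading: 1.5 percentage points)

- whether the excess of right-handed substrate over left-handed substrate among what is left of the two reaches 80 % by 4.0 h (yes / no)
- the highest excess of right-handed substrate over left-handed substrate among what is left of the two up to 4.0 h

- catalyst is single-handed; left-handed substrate and right-handed substrate are mirror images of each other, charged as a racemate, each of them at the stated concentration
- charges are per starting volume, the dose included; the dosed solution carries all of it

The dusk run reads 49 % right-handed substrate at 4.00 h, so the ceiling ratio allows 5.44 % left-handed substrate. The summer run, at half the flask's concentration, reads 9 % left-handed substrate at 4.00 h. I expect the flask to reach that level in half the time. With left-handed substrate and coupling partner nearly one to one, the integrated second-order tail falls as one over time, so I reckon that by 4.0 h the flask stands at 4.50 %, half that level. That is below the allowance, and it gives an excess near 83.2 %.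

The forecast says yes with a top of 85 %, "still rising at 4 h", above my figure.

The flask gives yes and a top of 90.3 %, above both estimates.

    coupling partner + catalyst + left-handed substrate → catalyst + left-handed product (k = 51.0 L² mol⁻² min⁻¹)
    coupling partner + catalyst + right-handed substrate → catalyst + right-handed product (k = 0.450 L² mol⁻² min⁻¹)
    2 coupling partner → self-condensation product (k = 0.0190 L mol⁻¹ min⁻¹)
    precatalyst → catalyst (k = 0.0320 min⁻¹)

The flask passes 80 % at 2.29 h, with right-handed substrate still at 49.0 %, and the selectivity factor is 113. At 4.00 h the flask holds 2.48 % left-handed against 48.7 % right-handed substrate, a ratio of 0.0509, below the ceiling ratio 0.111. The summer run at 5.00 h reads 9 % against 49 %, a ratio of 0.184, above the ceiling ratio, so its excess reads 69.0 %.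

All runs were generated by integration from invented constants, noise included.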